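## The problem

The target is a tricyclic polyprenylated acylphloroglucinol. Numbering used throughout: C1 and C5 are the bridgeheads of a bicyclo[3.3.1]nonane, C9 is the bridging ketone, C2–C4 complete ring A (C2 ketone, C3 bearing the 3,4-dihydroxybenzoyl group, C4 enol carbon), C6–C8 complete ring B (C6 ring-fusion CH, C7 prenylated CH, C8 gem-dimethyl carbon), and C10–C14 close the cycloheptane ring C from C5 to C6 (C10 CH2, C11 gem-dimethyl, C12 isopropenyl CH, C13 and C14 CH2). There are five stereocentres. C1 and C5 are quaternary and flank C9. C6 and C7 are contiguous on ring B, so C7 can set C6. C12 is insulated from all the others by CH2 groups and the quaternary C11, so it has to arrive with its own absolute configuration and be joined to ring B by a step that ring B controls. On ring B the C4 carbon at C5 is 1,3-cis to the C7 prenyl group and trans to the ring C bonds, so C4 must enter the more hindered face of ring B. C10 is neopentyl, so the C5–C10 bond cannot be made by alkylation. The molecule carries two prenyl groups and an isopropenyl group (no hydrogenation, ozonolysis or strong acid), an air-sensitive catechol, and an acidic 2-aroyl-1,3-dione that should stay masked until the end; the non-enolisable β-dicarbonyl units at C1 and C5 invite retro-Claisen cleavage. The aroyl group on C3 together with the oxygen on C4 is an opened 5-aryl-isoxazole. C4 can therefore be a nitrile oxide carbon on C5 and C3 an alkyne carbon of an aryl ynone on C1, and the four-atom tether C5–C9–C1–C2 then closes ring A.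

## Retrosynthesis

Target 41 is traced to enaminone 40 by hydrolysis of a vinylogous amide and loss of two aryl silyl ethers, and 40 to isoxazole 39 by N–O cleavage. No carbon–carbon bond is cut; the isoxazole carries C2, C3, C4 and the aroyl carbon at their final oxidation levels and hides the acidic triketone. The forward steps must spare three alkenes, which zerovalent molybdenum in wet acetonitrile and aqueous hydroxide do.

Isoxazole 39 is cut at C3–C4 and at the O–C(aryl) bond, giving nitrile oxide 38, made in the flask from aldoxime 36. The neighbouring cuts (a Claisen closure at C3–C4 or C2–C3 followed by C-aroylation of a triketone) would expose the enolisable trione early and need an O-to-C acyl transfer. The cycloaddition instead brings the aryl group in with the ring. The precursor has lost ring A and is a cis-fused ring B/ring C ketone with two arms. The forward step needs the two arms cis on ring B and needs the ynone to outrun the C7 prenyl alkene as dipolarophile.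

Ynone 36 is cut at the C2–alkyne bond to aldehyde 29 and alkyne 32 (acetylide addition, oxidation via 34 and 35). An ynone next to an enolisable C1–H would close to a γ-pyranone through the C9 enol oxygen. C1 is therefore made quaternary first, at the formyl stage: 29 comes from hydroxymethylene ketone 28 by C-prenylation, and 28 from ketone 27 by formylation at the only enolisable position. Hydroxylamine would add to an ynone, so the oxime is installed before the ynone as its tetrahydropyranyl ether (27 from keto aldehyde 26) and freed just before the key step. The prenylation has to put the formyl group on the face of C4.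

Keto aldehyde 26 is cut at C5–C4. Direct formylation of a C9 enolate would require the electrophile to enter syn to the C7 side chain and past the axial C8 methyl group, the face an angular enolate avoids. C4 is therefore delivered from the C9 oxygen: 26 from diol 25, oxasilolane 24, bromomethylsilyl ether 23, allylic alcohol 22 and enone 21. The temporary C9 carbinol is set against the axial C8 methyl group and transfers its configuration to C5 through a ring that can only be cis-fused.

Enone 21 is cut at C5=C10 (aldol condensation of keto aldehyde 19, the only way to make the neopentyl bond from a carbonyl) and then at C6–C14, leading through 18, 17, 16 and 15 to enone ester 5 and iodide 13. This is the convergent point: C12 comes in fragment 13, and C6 is set by conjugate addition anti to the C7 arm of 5. The ester arm of 15 is turned into the prenyl group while the ketone rests as its silyl enol ether.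

Enone ester 5 comes from cyclohexene ester 4 by allylic oxidation at C9. Ester 4 comes from allylic alcohol 2 by a Johnson–Claisen rearrangement that moves the carbinol chirality to C7 next to the gem-dimethyl carbon. Alcohol 2 comes from enone 1 by enantioselective reduction.

Iodide 13 is traced through iodo alcohol 12 and diol 11 to aldehyde acid 10, the product of cleaving epoxy ketone 9 between C14 and the old enone α-carbon. Ketone 9 comes from 6,6-dimethylcarvone 8 and this from (R)-carvone 6, whose isopropenyl-bearing carbon becomes C12. Alkyne 32 comes from aldehyde 31 and 3,4-dihydroxybenzaldehyde 30.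

## Roads not taken

Alternative 1: The cut is C5–C6. Forward, the silyl ketene acetal of a seven-membered allylic lactone (carbonyl C9, ring oxygen on C13) would undergo an Ireland–Claisen ring contraction to cycloheptene acid A1, with quaternary C5 and the C7-bearing chain on C6. Its merit is real and in one respect it is better than the chosen plan: both ring-fusion centres form in one suprafacial step, and their configuration is relayed from C13, which is adjacent to C12, so the isolated C12 centre is tied to the ring fusion without a chiral-pool fragment and without the five steps spent here on delivering C4. Its weak points are the C13=C14 double bond left in ring C, which would have to be reduced in the presence of an isopropenyl and a prenyl group; the medium-ring lactone; and C4 and C9 arriving as alcohol and acid, so that ring B still needs a Dieckmann closure and redox adjustment before ring A can be addressed. The chosen plan sets against it a ring C that never contains a superfluous alkene and a C9 ketone present from the start.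

Alternative 2: The cut is C10–C11. Forward, Fe(acac)3 and PhSiH3 would transfer a hydrogen atom to one of two isopropenyl groups on C12 of a ring B enone carrying an exocyclic methylene at C5; the tertiary C11 radical would add to C10 and the enolate would be protonated, giving fused ketone A2. This makes the neopentyl bond and ring C in one step from an achiral chain and would reach the ring B/ring C bicycle in considerably fewer steps than the route to 21; on step count it is the better road to that point. Against it: C12 is set by choosing between diastereotopic isopropenyl groups through a flexible seven-membered transition state remote from C6 and C7, and hydrogen-atom transfer would also engage the trisubstituted prenyl alkene. A2 also has hydrogen on C5, so C4 would have to be added to an enolate on the hindered face, with a choice between C5 and C1 enolisation. The chosen plan sets against it a C12 centre bought with carvone and a C5 centre set by tether.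

Alternative 3: The cuts are C5–C9 and C3–C4. Forward, irradiation would add the enol double bond of a 1,3-diketone across an exocyclic ketene acetal on ring C, and retro-aldol opening of the cyclobutanol would give ketal ketone A3, closing ring B and creating quaternary C5 in one photochemical operation with the aryl ketone already attached. That brevity at C5 is its advantage. Its weak points are the competing chromophores and [2+2] partners (aryl ketone, prenyl and isopropenyl groups), the hydrolytic lability of the ketene acetal, and above all that C2 is still absent in A3. Ring A would then need a one-carbon carbonyl inserted between the hindered tertiary C1 and C3 by double C-acylation. The chosen plan brings C2, C3 and the aroyl carbon as one ynone unit and lets the tether decide the regiochemistry of ring closure.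

Key step: step 29

Remarks on the chemistry:
- The sense of the oxazaborolidine reduction in step 1 is assigned with the enone double bond as the larger group; the enantiomeric catalyst would be used if the opposite sense were found.
- Compounds with a tetrahydropyranyl group are mixtures of epimers at the acetal carbon and 34 is a mixture at the carbinol carbon; neither centre survives.

## Route

Step 1
Reactants: 1 4,4-dimethylcyclohex-2-en-1-one
Product: 2 (1S)-4,4-dimethylcyclohex-2-en-1-ol
Conditions: (R)-Me-CBS oxazaborolidine (10 mol %), BH3·SMe2, THF, −20 °C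
Reagents that add atoms: none
Why: Corey–Bakshi–Shibata reduction of a cyclic enone; hydride is delivered to the face fixed by the catalyst, with the alkene acting as the large substituent, which should give the S carbinol that later becomes C7.

Step 2
Reactants: 2 (1S)-4,4-dimethylcyclohex-2-en-1-ol
Product: 4 ethyl 2-[(1S)-6,6-dimethylcyclohex-2-en-1-yl]acetate, via ketene acetal 3 (not isolated)
Conditions: MeC(OEt)3, EtCO2H (cat.), xylene, 140 °C, EtOH distilled off
Reagents that add atoms: triethyl orthoacetate, CC(OCC)(OCC)OCC
Why: Johnson–Claisen rearrangement; the suprafacial [3,3] shift forms the C7–C bond on the face the oxygen leaves, so the carbinol configuration is transferred to C7 beside the gem-dimethyl carbon, and the double bond moves to C5=C6.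

Step 3
Reactants: 4 ethyl 2-[(1S)-6,6-dimethylcyclohex-2-en-1-yl]acetate
Product: 5 ethyl 2-[(1S)-6,6-dimethyl-4-oxocyclohex-2-en-1-yl]acetate
Conditions: Rh2(cap)4 (cap = caprolactamate, 1 mol %), t-BuOOH, K2CO3, CH2Cl2, rt
Reagents that add atoms: tert-butyl hydroperoxide, CC(C)(C)OO
Why: Catalytic allylic C–H oxidation of a cyclohexene to the enone; the unhindered allylic CH2 (C9) should be oxidised in preference to the neopentyl methine C7, and the ester is the only other functional group.

Step 4
Reactants: 6 (R)-carvone
Product: 8 (5S)-2,6,6-trimethyl-5-(prop-1-en-2-yl)cyclohex-2-en-1-one, via 6-methylcarvone 7 (not isolated)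
Conditions: LiN(i-Pr)2, THF, −78 °C; MeI; then LiN(i-Pr)2, −78 °C; MeI, DMPU, −78 to 0 °C
Reagents that add atoms: iodomethane, CI
Why: Two kinetic α'-enolate methylations of an enone; the stereocentre (the future C12) is untouched and the new quaternary carbon becomes C11.

Step 5
Reactants: 8 (5S)-2,6,6-trimethyl-5-(prop-1-en-2-yl)cyclohex-2-en-1-one
Product: 9 (4S)-1,3,3-trimethyl-4-(prop-1-en-2-yl)-7-oxabicyclo[4.1.0]heptan-2-one (epoxide trans to isopropenyl)
Conditions: H2O2 (30 %), NaOH, MeOH, 0 °C
Reagents that add atoms: hydrogen peroxide, OO
Why: Weitz–Scheffer epoxidation is selective for the electron-poor enone alkene and leaves the isopropenyl group; the epoxide stereocentres are destroyed in the next step.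

Step 6
Reactants: 9 (4S)-1,3,3-trimethyl-4-(prop-1-en-2-yl)-7-oxabicyclo[4.1.0]heptan-2-one
Product: 10 (3S)-2,2-dimethyl-5-oxo-3-(prop-1-en-2-yl)pentanoic acid
Conditions: H5IO6, THF/H2O, rt
Reagents that add atoms: water, O; periodic acid, O=I(O)(O)(O)(O)O
Why: Periodic acid opens the epoxide to the diol and cleaves it, then cleaves the resulting 1,2-diketone, excising the old α-carbon as acetic acid and leaving C14 as aldehyde and C10 as acid; isolated alkenes are inert to periodate.

Step 7
Reactants: 10 (3S)-2,2-dimethyl-5-oxo-3-(prop-1-en-2-yl)pentanoic acid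
Product: 11 (3S)-2,2-dimethyl-3-(prop-1-en-2-yl)pentane-1,5-diol
Conditions: LiAlH4, THF, 0 °C to reflux
Reagents that add atoms: none
Why: Hydride reduction of aldehyde and acid (or of the cyclic lactol form) to the diol; the two hydroxyls differ as unhindered primary and neopentyl.

Step 8
Reactants: 11 (3S)-2,2-dimethyl-3-(prop-1-en-2-yl)pentane-1,5-diol
Product: 12 (3S)-5-iodo-2,2-dimethyl-3-(prop-1-en-2-yl)pentan-1-ol
Conditions: I2, PPh3, imidazole, Et2O/MeCN, 0 °C
Reagents that add atoms: iodine, II
Why: Appel-type iodination; displacement by iodide is fast at the unhindered C14 carbinol and very slow at the neopentyl C10 carbinol, so one equivalent of reagent should give the mono-iodide.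

Step 9
Reactants: 12 (3S)-5-iodo-2,2-dimethyl-3-(prop-1-en-2-yl)pentan-1-ol
Product: 13 tert-butyl{[(3S)-5-iodo-2,2-dimethyl-3-(prop-1-en-2-yl)pentyl]oxy}dimethylsilane
Conditions: t-BuMe2SiCl, imidazole, DMF, rt
Reagents that add atoms: tert-butylchlorodimethylsilane, CC(C)(C)[Si](C)(C)Cl
Why: Standard silylation; the ether protects the C10 oxygen through organometallic formation and hydride reduction.

Step 10
Reactants: 13 tert-butyl{[(3S)-5-iodo-2,2-dimethyl-3-(prop-1-en-2-yl)pentyl]oxy}dimethylsilane; 5 ethyl 2-[(1S)-6,6-dimethyl-4-oxocyclohex-2-en-1-yl]acetate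
Product: 15 triethylsilyl enol ether of the trans conjugate adduct (C6 chain anti to the C7 ester arm), via Grignard reagent 14 (not isolated)
Conditions: Mg, THF, rt; then CuBr·SMe2 (10 mol %), Et3SiCl, DMPU, 5, THF, −78 °C
Reagents that add atoms: chlorotriethylsilane, CC[Si](Cl)(CC)CC
Why: Copper-catalysed, silyl chloride-accelerated conjugate addition of a Grignard reagent; the nucleophile adds to C6 anti to the adjacent C7 substituent, the usual course for 4-substituted cyclohexenones, and the enolate is trapped as the silyl enol ether, which masks the C9 ketone and leaves the ester untouched at low temperature.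

Step 11
Reactants: 15 triethylsilyl enol ether ester
Product: 16 aldehyde (C7 arm CH2CHO; silyl enol ether and silyl ether intact)
Conditions: i-Bu2AlH, CH2Cl2, −78 °C
Reagents that add atoms: none
Why: Partial reduction of an ester to the aldehyde at low temperature; the ketone is protected as its enol ether, so the ester is the only reducible group.

Step 12
Reactants: 16 aldehyde
Product: 17 C7-prenyl silyl enol ether
Conditions: i-PrPPh3I, n-BuLi, THF, 0 °C; then 16, −78 °C to rt
Reagents that add atoms: isopropyltriphenylphosphonium iodide, CC(C)[P+](c1ccccc1)(c1ccccc1)c1ccccc1.[I-]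
Why: Wittig olefination with the non-stabilised isopropylidene ylide converts CH2CHO into the prenyl group; no stereochemical issue arises for a terminally dimethylated alkene.

Step 13
Reactants: 17 C7-prenyl silyl enol ether
Product: 18 keto alcohol (C9 ketone; C10 primary alcohol)
Conditions: Bu4NF, AcOH, THF, 0 °C to rt
Reagents that add atoms: none
Why: Fluoride cleaves the silyl enol ether to the ketone and the silyl ether to the neopentyl alcohol in one operation; the acetic acid buffer avoids base-induced side reactions.

Step 14
Reactants: 18 keto alcohol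
Product: 19 keto aldehyde (C10 aldehyde on the C11 quaternary carbon)
Conditions: Dess–Martin periodinane, NaHCO3, CH2Cl2, rt
Reagents that add atoms: none
Why: Mild oxidation of a hindered primary alcohol to a non-enolisable aldehyde without touching the alkenes.

Step 15
Reactants: 19 keto aldehyde
Product: 21 bicyclic enone (ring C closed; C5=C10 conjugated with C9=O), via aldol adduct 20 (not isolated)
Conditions: KOH, MeOH, 0.01 M, 40 °C
Reagents that add atoms: none
Why: Intramolecular aldol condensation; only the C5 enolate can reach the non-enolisable aldehyde (the C1 enolate would give a bridged ring), and dehydration makes the seven-membered ring closure irreversible and forms the neopentyl C5–C10 bond without an alkylation.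

Step 16
Reactants: 21 bicyclic enone
Product: 22 allylic alcohol (C9 hydroxyl cis to H6 and to the C7 prenyl group)
Conditions: i-Bu2AlH, CH2Cl2, −78 °C
Reagents that add atoms: none
Why: 1,2-Reduction of the enone; hydride should approach C9 from the face opposite the axial C8 methyl group (as for 3,3-dimethylcyclohexanones), placing the hydroxyl on the face of H6, and the minor epimer is separable and can be re-oxidised to 21.

Step 17
Reactants: 22 allylic alcohol
Product: 23 (bromomethyl)dimethylsilyl ether
Conditions: BrCH2SiMe2Cl, Et3N, DMAP (cat.), CH2Cl2, 0 °C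
Reagents that add atoms: (bromomethyl)chlorodimethylsilane, C[Si](C)(Cl)CBr
Why: Silylation of a secondary alcohol installs the Nishiyama–Stork tether that carries the future C4.

Step 18
Reactants: 23 (bromomethyl)dimethylsilyl ether
Product: 24 cis-fused oxasilolane (C4 bonded to C5; C10 now CH2)
Conditions: Bu3SnH (slow addition), AIBN, benzene, 80 °C
Reagents that add atoms: none
Why: 5-exo radical cyclisation of the α-silyl radical onto C5 of the allylic alkene, the known way of placing an angular carbon cis to a hydroxyl in fused cyclohexenols; the five-membered ring can only be cis-fused, so C4 is set on the face of the C9 oxygen (cis to H6, syn to the C7 prenyl group) whatever the steric bias of ring B, and the neopentyl-flanked C10 radical is then reduced.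

Step 19
Reactants: 24 cis-fused oxasilolane
Product: 25 diol (C9 secondary alcohol; C5 hydroxymethyl)
Conditions: KF, KHCO3, H2O2 (30 %), THF/MeOH, 40 °C
Reagents that add atoms: hydrogen peroxide, OO
Why: Tamao oxidation replaces the C–Si bond by C–OH with retention at carbon and frees the C9 hydroxyl; buffered peroxide does not epoxidise isolated alkenes.

Step 20
Reactants: 25 diol
Product: 26 β-keto aldehyde (C9 ketone; C5 formyl; cis ring fusion)
Conditions: Dess–Martin periodinane (excess), NaHCO3, CH2Cl2, rt
Reagents that add atoms: none
Why: Double oxidation under neutral conditions gives the non-enolisable β-keto aldehyde without retro-aldol or retro-Claisen cleavage; the C9 stereocentre is removed after it has set C5.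

Step 21
Reactants: 26 β-keto aldehyde
Product: 27 O-tetrahydropyranyl aldoxime (E)
Conditions: H2N–OTHP, pyridine, EtOH, rt
Reagents that add atoms: O-(tetrahydro-2H-pyran-2-yl)hydroxylamine, NOC1CCCCO1
Why: Oxime ether formation is selective for the aldehyde over the doubly flanked ketone; the protected oxime tolerates the base, palladium, acetylide and oxidant that follow and avoids any later exposure of an ynone to hydroxylamine.

Step 22
Reactants: 27 O-tetrahydropyranyl aldoxime
Product: 28 hydroxymethylene ketone (C1=CH–OH)
Conditions: NaH, HCO2Et, EtOH (cat.), THF, 0 °C to rt; aq. NH4Cl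
Reagents that add atoms: ethyl formate, CCOC=O
Why: Claisen formylation; C1 is the only enolisable position because C5 is quaternary, and the product is stabilised as its enolate.

Step 23
Reactants: 28 hydroxymethylene ketone
Product: 29 C1-formyl C1-prenyl ketone (formyl cis to the C5 oxime arm)
Conditions: Pd(PPh3)4 (5 mol %), prenyl methyl carbonate, THF, 40 °C
Reagents that add atoms: methyl (3-methylbut-2-en-1-yl) carbonate, COC(=O)OCC=C(C)C
Why: Tsuji–Trost allylation; the soft enolate attacks the CH2 terminus of the π-prenyl complex, and any O-prenyl enol ether re-ionises so that the C-alkylated product accumulates. The electrophile, being the second group to enter at C1, should add axially on the face away from the pseudoaxial C8 methyl group and the C7 prenyl group, which leaves the formyl group on the face of C4.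

Step 24
Reactants: 30 3,4-dihydroxybenzaldehyde
Product: 31 3,4-bis(tert-butyldimethylsilyloxy)benzaldehyde
Conditions: t-BuMe2SiCl, imidazole, DMF, rt
Reagents that add atoms: tert-butylchlorodimethylsilane, CC(C)(C)[Si](C)(C)Cl
Why: Standard silylation of the catechol, which must be protected against oxidation and acetylide chemistry.

Step 25
Reactants: 31 3,4-bis(tert-butyldimethylsilyloxy)benzaldehyde
Product: 32 4-ethynyl-1,2-bis(tert-butyldimethylsilyloxy)benzene
Conditions: Me3SiCHN2, n-BuLi, THF, −78 °C to rt
Reagents that add atoms: (trimethylsilyl)diazomethane, C[Si](C)(C)C=[N+]=[N-]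
Why: Colvin homologation of an aryl aldehyde to the terminal alkyne; it avoids the carbonate/methanol conditions that would cleave aryl silyl ethers.

Step 26
Reactants: 32 4-ethynyl-1,2-bis(tert-butyldimethylsilyloxy)benzene; 29 C1-formyl C1-prenyl ketone
Product: 34 propargylic alcohol (carbinol epimers), via lithium acetylide 33 (not isolated)
Conditions: n-BuLi, THF, −78 °C; then 29, −78 °C; aq. NH4Cl at −78 °C
Reagents that add atoms: none
Why: Acetylide addition to an aldehyde; the C9 ketone is flanked by two quaternary carbons and should not compete, and a cold quench prevents retro-aldol loss of the new arm.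

Step 27
Reactants: 34 propargylic alcohol
Product: 35 aryl ynone O-tetrahydropyranyl aldoxime
Conditions: Dess–Martin periodinane, NaHCO3, CH2Cl2, 0 °C
Reagents that add atoms: none
Why: Oxidation of a propargylic alcohol to the ynone; C1 is already quaternary, so no enol can add to the ynone.

Step 28
Reactants: 35 aryl ynone O-tetrahydropyranyl aldoxime
Product: 36 aryl ynone aldoxime
Conditions: pyridinium p-toluenesulfonate, MeOH, 40 °C
Reagents that add atoms: none
Why: Mild acid-catalysed acetal exchange frees the oxime; aryl silyl ethers and the ynone tolerate these conditions.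

Step 29
Reactants: 36 aryl ynone aldoxime
Product: 39 isoxazole-fused tricyclic 2,9-dione, via hydroximoyl chloride 37 (not isolated), via nitrile oxide 38 (not isolated)
Conditions: NaOCl (aq.), CH2Cl2, 0 °C to rt
Reagents that add atoms: none
Why: Hypochlorite chlorinates the aldoxime to hydroximoyl chloride 37, which loses HCl to nitrile oxide 38; this then adds across the ynone in a concerted [3+2] cycloaddition, the closest known reaction type being the intramolecular nitrile oxide–alkyne cycloaddition to ring-fused isoxazoles. Ring A closes by the C4–C3 bond as a six-membered carbocycle across the tether C5–C9–C1–C2 (exo with respect to the alkyne), and the isoxazole closes in the same event by the O–C(aryl) bond. No stereocentre is formed. Regiochemistry is fixed by the tether, since the other orientation would need a seven-membered bridged ring. The step needs the two arms cis on ring B, which steps 18 and 23 secure, and ring B must adopt the boat that the C7 prenyl group also prefers in the product. The electron-poor, linear ynone is the matched dipolarophile and should outrun the trisubstituted C7 prenyl alkene on the same face. The quaternary C5 shields the dipole and slows dimerisation, and the basic biphasic medium keeps hypochlorous acid away from the prenyl groups.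

Step 30
Reactants: 39 isoxazole-fused tricyclic 2,9-dione
Product: 40 enaminone (C4 amino; C3 aroyl)
Conditions: Mo(CO)6, MeCN/H2O, 80 °C
Reagents that add atoms: none
Why: Reductive N–O cleavage of an isoxazole by zerovalent molybdenum gives the β-amino enone; alkenes, ketones and silyl ethers are not reduced.

Step 31
Reactants: 40 enaminone
Product: 41 target compound
Conditions: LiOH, dioxane/H2O, 80 °C, degassed; then 1 M HCl
Reagents that add atoms: water, O
Why: Aqueous hydroxide hydrolyses the vinylogous amide to the enolised triketone (addition–elimination at C4) and cleaves both aryl silyl ethers; the triketone is protected as its enolate under these conditions, and exclusion of air protects the catecholate.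

## Compound list

1 | 4,4-dimethylcyclohex-2-en-1-one | CC1(C)CCC(=O)C=C1 | starting material
2 | (1S)-4,4-dimethylcyclohex-2-en-1-ol | O[C@@H]1C=CC(C)(C)CC1 | intermediate
3 | 1-ethoxyvinyl ether of 2 (mixed ketene acetal, formed in the flask) | C=C(OCC)O[C@@H]1C=CC(C)(C)CC1 | intermediate
4 | ethyl 2-[(1S)-6,6-dimethylcyclohex-2-en-1-yl]acetate | CCOC(=O)C[C@H]1C=CCCC1(C)C | intermediate
5 | ethyl 2-[(1S)-6,6-dimethyl-4-oxocyclohex-2-en-1-yl]acetate | CCOC(=O)C[C@H]1C=CC(=O)CC1(C)C | intermediate
6 | (R)-carvone, (5R)-2-methyl-5-(prop-1-en-2-yl)cyclohex-2-en-1-one | CC1=CC[C@@H](C(C)=C)CC1=O | starting material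
7 | (5R)-2,6-dimethyl-5-(prop-1-en-2-yl)cyclohex-2-en-1-one, C6 epimers (formed in the flask) | CC1=CC[C@@H](C(C)=C)C(C)C1=O | intermediate
8 | (5S)-2,6,6-trimethyl-5-(prop-1-en-2-yl)cyclohex-2-en-1-one | CC1=CC[C@@H](C(C)=C)C(C)(C)C1=O | intermediate
9 | (4S)-1,3,3-trimethyl-4-(prop-1-en-2-yl)-7-oxabicyclo[4.1.0]heptan-2-one, epoxide oxygen trans to the isopropenyl group | C[C@@]12O[C@@H]1C[C@@H](C(C)=C)C(C)(C)C2=O | intermediate
10 | (3S)-2,2-dimethyl-5-oxo-3-(prop-1-en-2-yl)pentanoic acid | O=CC[C@@H](C(C)=C)C(C)(C)C(=O)O | intermediate
11 | (3S)-2,2-dimethyl-3-(prop-1-en-2-yl)pentane-1,5-diol | OCC[C@@H](C(C)=C)C(C)(C)CO | intermediate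
12 | (3S)-5-iodo-2,2-dimethyl-3-(prop-1-en-2-yl)pentan-1-ol | ICC[C@@H](C(C)=C)C(C)(C)CO | intermediate
13 | tert-butyl{[(3S)-5-iodo-2,2-dimethyl-3-(prop-1-en-2-yl)pentyl]oxy}dimethylsilane | ICC[C@@H](C(C)=C)C(C)(C)CO[Si](C)(C)C(C)(C)C | intermediate
14 | Grignard reagent of 13 (formed in the flask) | I[Mg]CC[C@@H](C(C)=C)C(C)(C)CO[Si](C)(C)C(C)(C)C | intermediate
15 | ethyl 2-[(1S,2S)-2-{(3S)-5-(tert-butyldimethylsilyloxy)-4,4-dimethyl-3-(prop-1-en-2-yl)pentyl}-6,6-dimethyl-4-(triethylsilyloxy)cyclohex-3-en-1-yl]acetate; ring substituents trans | CC(C)(C)[Si](C)(C)OCC(C)(C)[C@H](C(C)=C)CC[C@H]1[C@H](CC(=O)OCC)C(C)(C)CC(O[Si](CC)(CC)CC)=C1 | intermediate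
16 | aldehyde from 15 (C7 arm CH2CHO; same configuration) | CC(C)(C)[Si](C)(C)OCC(C)(C)[C@H](C(C)=C)CC[C@H]1[C@H](CC=O)C(C)(C)CC(O[Si](CC)(CC)CC)=C1 | intermediate
17 | C7-prenyl triethylsilyl enol ether (same configuration) | CC(C)(C)[Si](C)(C)OCC(C)(C)[C@H](C(C)=C)CC[C@H]1[C@H](CC=C(C)C)C(C)(C)CC(O[Si](CC)(CC)CC)=C1 | intermediate
18 | trans-3-[(3S)-5-hydroxy-4,4-dimethyl-3-(prop-1-en-2-yl)pentyl]-5,5-dimethyl-4-(3-methylbut-2-enyl)cyclohexan-1-one, C6 and C7 as in 41 | OCC(C)(C)[C@H](C(C)=C)CC[C@H]1[C@H](CC=C(C)C)C(C)(C)CC(=O)C1 | intermediate
19 | keto aldehyde: 18 with C10 as CHO | O=CC(C)(C)[C@H](C(C)=C)CC[C@H]1[C@H](CC=C(C)C)C(C)(C)CC(=O)C1 | intermediate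
20 | aldol adduct: ring B/ring C β-hydroxy ketone with C5–C10 bond, mixture at C5 and C10 (formed in the flask) | C=C(C)[C@@H]1CC[C@H]2[C@H](CC=C(C)C)C(C)(C)CC(=O)C2C(O)C1(C)C | intermediate
21 | bicyclic enone: ring B C9 ketone conjugated with the C5=C10 double bond of ring C; C6, C7, C12 as in 41 | C=C(C)[C@@H]1CC[C@H]2[C@H](CC=C(C)C)C(C)(C)CC(=O)C2=CC1(C)C | intermediate
22 | allylic alcohol: 21 with C9–OH cis to H6 | C=C(C)[C@@H]1CC[C@H]2[C@H](CC=C(C)C)C(C)(C)C[C@H](O)C2=CC1(C)C | intermediate
23 | (bromomethyl)dimethylsilyl ether of 22 | C=C(C)[C@@H]1CC[C@H]2[C@H](CC=C(C)C)C(C)(C)C[C@H](O[Si](C)(C)CBr)C2=CC1(C)C | intermediate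
24 | cis-fused oxasilolane: C9–O–SiMe2–CH2(C4)–C5; ring fusion C5–C10/C6–C14 cis | C=C(C)[C@@H]1CC[C@H]2[C@H](CC=C(C)C)C(C)(C)C[C@@H]3O[Si](C)(C)C[C@]23CC1(C)C | intermediate
25 | diol: C9–OH and C5–CH2OH, both cis to H6 | C=C(C)[C@@H]1CC[C@H]2[C@H](CC=C(C)C)C(C)(C)C[C@H](O)[C@@]2(CO)CC1(C)C | intermediate
26 | β-keto aldehyde: cis-fused ring B/ring C C9 ketone with C5–CHO cis to H6 | C=C(C)[C@@H]1CC[C@H]2[C@H](CC=C(C)C)C(C)(C)CC(=O)[C@@]2(C=O)CC1(C)C | intermediate
27 | (E)-O-(tetrahydropyran-2-yl) aldoxime of 26 | C=C(C)[C@@H]1CC[C@H]2[C@H](CC=C(C)C)C(C)(C)CC(=O)[C@@]2(/C=N/OC3CCCCO3)CC1(C)C | intermediate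
28 | C1-hydroxymethylene ketone (H-bonded enol) | C=C(C)[C@@H]1CC[C@H]2[C@H](CC=C(C)C)C(C)(C)/C(=C/O)C(=O)[C@@]2(/C=N/OC3CCCCO3)CC1(C)C | intermediate
29 | C1-formyl C1-prenyl ketone; formyl cis to the C5 oxime arm, C1 prenyl trans to C7 prenyl | C=C(C)[C@@H]1CC[C@H]2[C@H](CC=C(C)C)C(C)(C)[C@](CC=C(C)C)(C=O)C(=O)[C@@]2(/C=N/OC3CCCCO3)CC1(C)C | intermediate
30 | 3,4-dihydroxybenzaldehyde | O=Cc1ccc(O)c(O)c1 | starting material
31 | 3,4-bis(tert-butyldimethylsilyloxy)benzaldehyde | O=Cc1ccc(O[Si](C)(C)C(C)(C)C)c(O[Si](C)(C)C(C)(C)C)c1 | intermediate
32 | 4-ethynyl-1,2-bis(tert-butyldimethylsilyloxy)benzene | C#Cc1ccc(O[Si](C)(C)C(C)(C)C)c(O[Si](C)(C)C(C)(C)C)c1 | intermediate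
33 | lithium acetylide of 32 (formed in the flask) | [Li]C#Cc1ccc(O[Si](C)(C)C(C)(C)C)c(O[Si](C)(C)C(C)(C)C)c1 | intermediate
34 | propargylic alcohol: C1 bears prenyl and CH(OH)C≡C-aryl (carbinol epimers) | C=C(C)[C@@H]1CC[C@H]2[C@H](CC=C(C)C)C(C)(C)[C@](CC=C(C)C)(C(O)C#Cc3ccc(O[Si](C)(C)C(C)(C)C)c(O[Si](C)(C)C(C)(C)C)c3)C(=O)[C@@]2(/C=N/OC4CCCCO4)CC1(C)C | intermediate
35 | aryl ynone O-tetrahydropyranyl aldoxime | C=C(C)[C@@H]1CC[C@H]2[C@H](CC=C(C)C)C(C)(C)[C@](CC=C(C)C)(C(=O)C#Cc3ccc(O[Si](C)(C)C(C)(C)C)c(O[Si](C)(C)C(C)(C)C)c3)C(=O)[C@@]2(/C=N/OC4CCCCO4)CC1(C)C | intermediate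
36 | aryl ynone (E)-aldoxime | C=C(C)[C@@H]1CC[C@H]2[C@H](CC=C(C)C)C(C)(C)[C@](CC=C(C)C)(C(=O)C#Cc3ccc(O[Si](C)(C)C(C)(C)C)c(O[Si](C)(C)C(C)(C)C)c3)C(=O)[C@@]2(/C=N/O)CC1(C)C | intermediate
37 | hydroximoyl chloride of 36 (formed in the flask) | C=C(C)[C@@H]1CC[C@H]2[C@H](CC=C(C)C)C(C)(C)[C@](CC=C(C)C)(C(=O)C#Cc3ccc(O[Si](C)(C)C(C)(C)C)c(O[Si](C)(C)C(C)(C)C)c3)C(=O)[C@@]2(C(Cl)=NO)CC1(C)C | intermediate
38 | nitrile oxide on C5 with prenyl and aryl ynone on C1 (formed in the flask) | C=C(C)[C@@H]1CC[C@H]2[C@H](CC=C(C)C)C(C)(C)[C@](CC=C(C)C)(C(=O)C#Cc3ccc(O[Si](C)(C)C(C)(C)C)c(O[Si](C)(C)C(C)(C)C)c3)C(=O)[C@]2(CC1(C)C)C#[N+][O-] | intermediate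
39 | isoxazole-fused tricyclic 2,9-dione with the bis-silylated aryl group on the isoxazole | C=C(C)[C@@H]1CC[C@H]2[C@H](CC=C(C)C)C(C)(C)[C@]3(CC=C(C)C)C(=O)c4c(-c5ccc(O[Si](C)(C)C(C)(C)C)c(O[Si](C)(C)C(C)(C)C)c5)onc4[C@@]2(CC1(C)C)C3=O | intermediate
40 | enaminone: C4 amino, C3 3,4-bis(silyloxy)benzoyl, C2 and C9 ketones | C=C(C)[C@@H]1CC[C@H]2[C@H](CC=C(C)C)C(C)(C)[C@]3(CC=C(C)C)C(=O)C(C(=O)c4ccc(O[Si](C)(C)C(C)(C)C)c(O[Si](C)(C)C(C)(C)C)c4)=C(N)[C@@]2(CC1(C)C)C3=O | intermediate
41 | CNP0140614.2 | C=C(C)[C@@H]1CC[C@H]2[C@H](CC=C(C)C)C(C)(C)[C@]3(CC=C(C)C)C(=O)C(C(=O)c4ccc(O)c(O)c4)=C(O)[C@@]2(CC1(C)C)C3=O | target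

## Step count and least certain steps

Total: 31 steps. Longest linear sequence: 26 steps (steps 4–23 from (R)-carvone, then steps 26–31). The ring B branch (steps 1–3) and the alkyne branch (steps 24–25) join it at steps 10 and 26.

Step 29 (key step). The nitrile oxide may add instead to the C7 prenyl alkene on the same face or dimerise, hypochlorite may attack the ynone or chlorinate the prenyl groups, and the boat conformation of ring B needed to bring the two arms together may be too costly. Fallback: from 36, the aldoxime is dehydrated (Burgess reagent) to the nitrile ynone F1; pyrrolidine is added to the ynone and the enaminone hydrolysed with aqueous acetic acid to the nitrile 1,3-diketone F2; a Lewis acid (SnCl4) then promotes addition of the diketone carbon C3 to the nitrile, a known route from β-dicarbonyls and nitriles to β-enaminones. This forms the same C3–C4 bond without a dipole and rejoins the route at 40.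

Step 18. The silylmethyl radical may close in the 6-endo sense onto C10 or be reduced before it cyclises, since C5 is a fully substituted alkene carbon.

Step 23. Alkylation at a fully substituted carbon beside the gem-dimethyl group may stop at oxygen, may give the branched (reverse prenyl) isomer, or may take place on the other face of the enolate. Fallback, for use if the second electrophile proves to enter the face opposite to the one assumed: from 27, the C1 enolate (LiN(SiMe3)2) is alkylated with prenyl bromide to the C1-prenyl ketone F3; its enolate is then added to the arylpropynal F4 (from 32, n-BuLi then DMF), so that the acyl carbon is the last group to enter. This rejoins the route at 34.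

Step 15. Seven-membered ring closure may be slower than intermolecular aldol reaction or Cannizzaro-type loss of the non-enolisable aldehyde under hydroxide. Fallback: from 17, N-bromosuccinimide converts the silyl enol ether into the α-bromo ketone F5; HF·pyridine gives the bromo alcohol F6 and Dess–Martin periodinane the bromo aldehyde F7; SmI2 then generates the C5 samarium enolate regiospecifically and closes the ring in a Reformatsky-type aldol that is irreversible at low temperature, giving 20, which is dehydrated (MsCl, Et3N, then DBU) to rejoin the route at 21.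

## Further compounds

F1 | step 29 | nitrile ynone: 36 with C5–C≡N in place of the aldoxime | C=C(C)[C@@H]1CC[C@H]2[C@H](CC=C(C)C)C(C)(C)[C@](CC=C(C)C)(C(=O)C#Cc3ccc(O[Si](C)(C)C(C)(C)C)c(O[Si](C)(C)C(C)(C)C)c3)C(=O)[C@@]2(C#N)CC1(C)C
F2 | step 29 | nitrile 1,3-diketone: C1 bears prenyl and C(=O)CH2C(=O)-aryl, C5 bears C≡N | C=C(C)[C@@H]1CC[C@H]2[C@H](CC=C(C)C)C(C)(C)[C@](CC=C(C)C)(C(=O)CC(=O)c3ccc(O[Si](C)(C)C(C)(C)C)c(O[Si](C)(C)C(C)(C)C)c3)C(=O)[C@@]2(C#N)CC1(C)C
F3 | step 23 | C1-prenyl ketone: 27 with one prenyl group on C1 (C1 epimers) | C=C(C)[C@@H]1CC[C@H]2[C@H](CC=C(C)C)C(C)(C)C(CC=C(C)C)C(=O)[C@@]2(/C=N/OC3CCCCO3)CC1(C)C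
F4 | step 23 | 3-[3,4-bis(tert-butyldimethylsilyloxy)phenyl]prop-2-ynal | O=CC#Cc1ccc(O[Si](C)(C)C(C)(C)C)c(O[Si](C)(C)C(C)(C)C)c1
F5 | step 15 | α-bromo ketone: C5–Br, C9 ketone, C10 silyl ether (C5 epimers) | CC(C)(C)[Si](C)(C)OCC(C)(C)[C@H](C(C)=C)CC[C@H]1[C@H](CC=C(C)C)C(C)(C)CC(=O)C1Br
F6 | step 15 | bromo keto alcohol: F5 with free C10 hydroxyl | OCC(C)(C)[C@H](C(C)=C)CC[C@H]1[C@H](CC=C(C)C)C(C)(C)CC(=O)C1Br
F7 | step 15 | bromo keto aldehyde: F6 with C10 as CHO | O=CC(C)(C)[C@H](C(C)=C)CC[C@H]1[C@H](CC=C(C)C)C(C)(C)CC(=O)C1Br
A1 | alternative 1 | cycloheptene acid with quaternary C5 (CH2O-p-methoxybenzyl and CO2H) and the C7–C1 ester chain on C6 | C=C(C)[C@@H]1C=C[C@@H]([C@H](CC=C(C)C)C(C)(C)CC(=O)OC)[C@@](CC1(C)C)(COCc2ccc(OC)cc2)C(=O)O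
A2 | alternative 2 | cis-fused ring B/ring C C9 ketone with hydrogen on C5 | C=C(C)[C@@H]1CC[C@H]2[C@H](CC=C(C)C)C(C)(C)CC(=O)[C@H]2CC1(C)C
A3 | alternative 3 | cis-fused ring B ketone with C1 prenyl and the dioxolane-protected aroylacetyl chain on C5 | C=C(C)[C@@H]1CC[C@H]2[C@H](CC=C(C)C)C(C)(C)[C@@H](CC=C(C)C)C(=O)[C@]2(CC1(C)C)C3(CC(=O)c4ccc(O[Si](C)(C)C(C)(C)C)c(O[Si](C)(C)C(C)(C)C)c4)OCCO3
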